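At 30 h I was to read target in the flasks south-east, south, north-west and east, which differ in their charge of partner.

| flask | substrate | partner | free catalyst | remark | time |
|---|---|---|---|---|---|
| eta | 1.5 M | 0.28 M (in portions, 3) | 1.1 mM | run made earlier; portions every 3.0 h |  |
| zeta | 1.5 M | 2.2 M (in portions, 3) | 1.1 mM | run made earlier; portions every 3.0 h |  |
| south-east | 1.5 M | 0.400 M (in portions, 3) | 1.1 mM | the portions of partner follow each other after 3.0 h, the first at the start | 30 h |
| south | 1.5 M | 0.800 M (in portions, 3) | 1.1 mM | the portions of partner follow each other after 3.0 h, the first at the start | 30 h |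
| north-west | 1.5 M | 1.50 M (in portions, 3) | 1.1 mM | the portions of partner follow each other after 3.0 h, the first at the start | 30 h |
| east | 1.5 M | 3.00 M (in portions, 3) | 1.1 mM | the portions of partner follow each other after 3.0 h, the first at the start | 30 h |

- eta (time / h: target / %, substrate / %): 2.50: 1.3, 98.6; 4.00: 1.4, 98.5; 6.00: 3.1, 96.6; 8.00: 5.0, 95.6; 12.0: 7.8, 92.3; 20.0: 11.6, 88.3; 30.0: 13.9, 85.3
- zeta (time / h: target / %, substrate / %): 4.00: 9.7, 89.9; 8.00: 21.5, 75.5; 12.0: 30.6, 62.1; 15.0: 34.9, 53.6; 20.0: 38.9, 41.9; 25.0: 41.6, 34.1; 30.0: 41.2, 27.9

(standard deviation of a reading: 0.3 percentage points)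

- the analysis behind the earlier runs scatters by 0.3 percentage points, standard deviation
- "hardly changes" means that all values lie within two and a half points (for a concentration: within two and a half percent of the largest)

1. amount of target at the end, in percent of the substrate charged for south-east, south, north-west, east, in this order
2. how the row runs (rises, then falls / hardly changes / rises all the way / falls all the way / falls, then rises)

At 30.0 h, target and substrate in the eta run add up to 99.2 % of the charge, but in the zeta run to 69.1 %, so in zeta target was being lost onward. In zeta it stood level within the scatter from 25.0 h to 30.0 h.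

Let s be the fraction of substrate left and x the fraction of target. I assumed that making and losing target carry the same factor of partner and catalyst, which then cancels in their ratio. Where x stands level, making equals loss, so substrate over target there gives κ = 0.749: this selectivity factor, the loss per unit of target over the making per unit of substrate, is a reading from zeta.

Integrating x against ln s gives x = (s^κ − s)/(1 − κ), whose top lies at s = 31.6 %.

I also needed s at the end. The value of ln(1/s) per molar of partner charged was 0.568 L mol⁻¹ in eta, about the same as the 0.580 L mol⁻¹ in zeta, so I took it as proportional to the charge and used zeta's figure. That gave me 18.9 %, 31.0 %, 40.7 % and 38.3 %.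

The forecast was 19.5 %, 30 %, 38.5 % and 37 %, a row that rises, then falls: “The maximum lies near 2 M, so east is past the peak, though only slightly.”

The flasks gave 19.0 %, 31.7 %, 41.6 % and 34.8 %, so the row rises, then falls.

    partner + free catalyst + target → free catalyst + over-reaction product (k = 0.0126 L² mol⁻² s⁻¹)
    substrate + free catalyst ⇌ catalyst intermediate A (K = 0.620 L mol⁻¹, k = 0.0654 L mol⁻¹ s⁻¹)
    partner + catalyst intermediate A ⇌ catalyst intermediate B (K = 1.61 L mol⁻¹, k = 0.0629 L mol⁻¹ s⁻¹)
    catalyst intermediate C → free catalyst + target (k = 1.54 s⁻¹)
    catalyst intermediate B → catalyst intermediate C (k = 0.0519 s⁻¹)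

North-west ended with substrate at 41.8 %, higher than the top at 31.6 %, and the formula gives target 40.8 % against 41.6 %. East ended with substrate at 18.3 %, lower than the top, and the formula gives 38.8 % against 34.8 %. In east, target stood at 18.2 % at 6.00 h and at 34.8 % at 30.0 h, and over-reaction product at 1.94 % and 46.8 % at those times, with 36 % of the partner charge still there, unbound, at the end. Left on to 300 h, east held target at 4.46 % and over-reaction product at 95.3 %.

The readings come from a simulation with constants of no real substance.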